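The C12–C13 bond between the decalin (rings A and B) and the butenolide-bearing side chain is the disconnection on which everything rests. C13, the carbon that carries the O–OH group, a methyl group and the C14=C15 alkene, is a tertiary allylic hydroperoxide. It can therefore arise from stereoinvertive H2O2 opening of a 13,14-epoxide followed by dehydration toward C15, so it may be an sp2 carbon at the moment of union. The key step is a nickel-catalysed reductive cross-electrophile coupling of two electrophilic carbons: the primary C12 bromide of a larixol-derived decalin and the (E)-C13 alkenyl bromide of an (S)-butenolide. One operation joins both halves as a geometrically defined 13(14)-alkene.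

Key step: step 14

Remark: labdane-type numbering is used (ring A C1–C5/C10, ring B C5–C10, ester carbon C18 and methyl C19 on C4, methyls C17 on C8 and C20 on C10, side chain C11–C16); (+)-larixol is taken as a commercial natural product, and the ProPhenol enantiomer is the one that delivers the (S)-carbinol (the (R,R)-ligand is written; its mirror image is equally available).

Step 1
Reactants: 1 (+)-larixol [(13S)-labda-8(17),14-diene-6α,13-diol]
Product: 2 6α-hydroxy-14,15-dinorlabd-8(17)-en-13-one
Conditions: KMnO4, MgSO4, acetone–H2O, 0 °C to rt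
Reagents that add atoms: none
Why: Permanganate cleavage of a tertiary vinyl carbinol (dihydroxylation of the unhindered vinyl group, then glycol and ketol cleavage) should excise C14 and C15 and leave the C13 methyl ketone, the hindered exocyclic 8(17)-alkene reacting more slowly; no stereocentre is formed and C13 of 1 disappears.

Step 2
Reactants: 2 6α-hydroxy-14,15-dinorlabd-8(17)-en-13-one
Product: 3 8α,17-epoxy-6α-hydroxy-13,14,15,16-tetranorlabdan-12-yl acetate
Conditions: mCPBA (excess), NaHCO3, CH2Cl2, 0 to 40 °C
Reagents that add atoms: 3-chloroperbenzoic acid, OOC(=O)c1cccc(Cl)c1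
Why: Prilezhaev epoxidation of the 1,1-disubstituted alkene from the α face (opposite the axial C10 methyl) fixes the later C8 configuration, and Baeyer–Villiger oxidation of the methyl ketone with migration of primary C12 in preference to methyl gives the C12 acetate.

Step 3
Reactants: 3 8α,17-epoxy-6α-hydroxy-13,14,15,16-tetranorlabdan-12-yl acetate
Product: 4 6α,18:8α,17-diepoxy-13,14,15,16-tetranorlabdan-12-yl acetate
Conditions: PhI(OAc)2, I2, cyclohexane, visible light, 30 °C
Reagents that add atoms: none
Why: In this Suárez hypoiodite reaction the equatorial 6α-oxyl radical abstracts a hydrogen from the parallel (peri) equatorial 4α-methyl C18 by 1,5-hydrogen transfer and iodination with ring closure gives the tetrahydrofuran, so C4 becomes a stereocentre (oxygenated C18 α, methyl C19 β) purely through the geometry of the trans-decalin.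

Step 4
Reactants: 4 6α,18:8α,17-diepoxy-13,14,15,16-tetranorlabdan-12-yl acetate
Product: 5 6α,18-epoxy-13,14,15,16-tetranorlabdane-8α,12-diol
Conditions: LiAlH4, THF, 0 °C to rt
Reagents that add atoms: none
Why: Hydride opens the spiro-epoxide at its CH2 terminus (SN2), which leaves the 8α-oxygen as the tertiary alcohol and turns C17 into the 8β-methyl group, and it reductively removes the acetate while the tetrahydrofuran is inert.

Step 5
Reactants: 5 6α,18-epoxy-13,14,15,16-tetranorlabdane-8α,12-diol
Product: 6 6α,18-epoxy-8α-hydroxy-13,14,15,16-tetranorlabdan-12-yl acetate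
Conditions: Ac2O, pyridine, CH2Cl2, 0 °C
Reagents that add atoms: acetic anhydride, CC(=O)OC(C)=O
Why: Acylation is selective for the unhindered primary alcohol over the tertiary 8α-hydroxyl and masks C12–OH against the oxidant of the next step.

Step 6
Reactants: 6 6α,18-epoxy-8α-hydroxy-13,14,15,16-tetranorlabdan-12-yl acetate
Product: 7 12-acetoxy-8α-hydroxy-13,14,15,16-tetranorlabdan-18,6α-olide
Conditions: RuCl3·xH2O (cat.), NaIO4, CCl4–MeCN–H2O, rt
Reagents that add atoms: sodium periodate (oxygen delivered through RuO4), [Na+].[O-]I(=O)(=O)=O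
Why: RuO4 formed in situ oxidises the ether methylene C18 to the γ-lactone (the other α-hydrogen, at C6, is axial and shielded by the two axial methyls), which brings C18 to the acid level while the tertiary alcohol and the acetate are inert.

Step 7
Reactants: 7 12-acetoxy-8α-hydroxy-13,14,15,16-tetranorlabdan-18,6α-olide
Product: 9 methyl 6α,8α,12-trihydroxy-13,14,15,16-tetranorlabdan-18-oate, via potassium trihydroxy carboxylate 8 (not isolated)
Conditions: KOH, MeOH–H2O, 70 °C; CO2 to pH 8, evaporate; MeI, DMF, rt
Reagents that add atoms: potassium hydroxide, [K+].[OH-]; iodomethane, CI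
Why: Saponification opens the lactone and cleaves the acetate, and SN2 methylation of the carboxylate salt, which is never acidified and so cannot relactonise, gives the methyl ester with all ring stereocentres untouched.

Step 8
Reactants: 9 methyl 6α,8α,12-trihydroxy-13,14,15,16-tetranorlabdan-18-oate
Product: 10 methyl 6α,8α,12-tris(triethylsilyloxy)-13,14,15,16-tetranorlabdan-18-oate
Conditions: Et3SiOTf, 2,6-lutidine, CH2Cl2, −78 to 0 °C
Reagents that add atoms: triethylsilyl triflate, CC[Si](CC)(CC)OS(=O)(=O)C(F)(F)F
Why: The silyl triflate silylates all three hydroxyls, and the 6α- and 8α-ethers are needed later to prevent lactonisation and attack of the 8-oxygen on C12 or C13.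

Step 9
Reactants: 10 methyl 6α,8α,12-tris(triethylsilyloxy)-13,14,15,16-tetranorlabdan-18-oate
Product: 11 methyl 12-bromo-6α,8α-bis(triethylsilyloxy)-13,14,15,16-tetranorlabdan-18-oate
Conditions: Ph3PBr2, CH2Cl2, 0 °C to rt
Reagents that add atoms: dibromotriphenylphosphorane, BrP(Br)(c1ccccc1)(c1ccccc1)c1ccccc1
Why: Direct conversion of a silyl ether into a bromide runs through an alkoxyphosphonium ion that must be opened by SN2 attack of bromide at carbon, so only the primary C12 ether should react and the hindered secondary and tertiary silyl ethers stay.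

Step 10
Reactants: 12 pent-3-yn-1-ol
Product: 14 (E)-4-bromopent-3-en-1-ol, via alkenylzirconocene 13 (not isolated)
Conditions: Cp2Zr(H)Cl (2.5 equiv), THF, rt to 40 °C; NBS, 0 °C
Reagents that add atoms: N-bromosuccinimide, O=C1CCC(=O)N1Br
Why: Hydrozirconation is a syn addition whose regiochemistry equilibrates with excess Zr–H to zirconium on the less hindered, methyl-bearing alkyne carbon, and bromination of the C–Zr bond with retention gives the (E)-alkenyl bromide.

Step 11
Reactants: 14 (E)-4-bromopent-3-en-1-ol
Product: 15 (E)-4-bromopent-3-enal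
Conditions: Dess–Martin periodinane, NaHCO3, CH2Cl2, 0 °C
Reagents that add atoms: none
Why: Dess–Martin oxidation under buffered, non-basic conditions should give the β,γ-unsaturated aldehyde without migration of the double bond, and it is used at once.

Step 12
Reactants: 15 (E)-4-bromopent-3-enal; 16 methyl propiolate
Product: 18 methyl (4S,6E)-7-bromo-4-hydroxyoct-6-en-2-ynoate, via methylzinc alkynide 17 (not isolated)
Conditions: Me2Zn, (R,R)-ProPhenol [2,6-bis{[(R)-2-(hydroxydiphenylmethyl)pyrrolidin-1-yl]methyl}-4-methylphenol, 20 mol %], Ph3PO (cat.), toluene, 4 °C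
Reagents that add atoms: none
Why: In this catalytic enantioselective alkynylation the dinuclear zinc–ProPhenol complex delivers the zinc acetylide of methyl propiolate to one enantiotopic face of the aldehyde, which sets the C16 carbinol as S by reagent control.

Step 13
Reactants: 18 methyl (4S,6E)-7-bromo-4-hydroxyoct-6-en-2-ynoate
Product: 20 (5S)-5-[(2E)-3-bromobut-2-en-1-yl]-4-methylfuran-2(5H)-one, via hydroxy enoate 19 (not isolated)
Conditions: Me2CuLi (from MeLi, CuI), THF, −78 °C; aq. NH4Cl, then rt
Reagents that add atoms: lithium dimethylcuprate, [Li+].C[Cu-]C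
Why: Syn carbocupration of the ynoate places the ester cis to the carbinol carbon, so the (Z)-γ-hydroxy enoate lactonises on quench to the 4-methylbutenolide, while the C16 stereocentre is untouched and the alkenyl bromide is inert at −78 °C.

Step 14
Reactants: 11 methyl 12-bromo-6α,8α-bis(triethylsilyloxy)-13,14,15,16-tetranorlabdan-18-oate; 20 (5S)-5-[(2E)-3-bromobut-2-en-1-yl]-4-methylfuran-2(5H)-one (1.5 equiv)
Product: 21 coupled (13E)-alkene: bromide 11 joined at C12 to C13 of the chain C13(CH3)=C14H–C15H2–C16, where C16 (S) is C5 of the 4-methylbutenolide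
Conditions: NiBr2(dme) (10 mol %), 4,4'-di-tert-butyl-2,2'-bipyridine (10 mol %), Zn dust, DMA, 40 °C
Reagents that add atoms: none
Why: Bipyridine-ligated zerovalent nickel inserts into the C13–Br bond of 20 with retention of the E geometry, a monovalent nickel species abstracts bromine from 11 to give the primary C12 radical, and capture of that radical at nickel followed by reductive elimination forms the C12–C13 bond while zinc turns the catalyst over. The closest known reaction type is the nickel-catalysed reductive cross-electrophile coupling of primary alkyl bromides with alkenyl bromides. No ring is closed and no stereocentre is created; the 13E geometry is inherited from 20 and later lets the chiral ketone catalyst choose the C13 face. The step needs cross-coupling over homo-coupling and reaction at the alkenyl bromide in preference to the butenolide: the first is secured by the different activation modes of sp2 and sp3 halides (two-electron insertion versus radical formation), the second by the β,β-disubstituted, poorly radical-accepting enoate of the butenolide. The medium is neutral, so the C16–H of the butenolide is not epimerised, and the silyl ether on the 8-oxygen stops it from displacing the C12 halide.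

Step 15
Reactants: 21 coupled (13E)-alkene
Product: 22 (13S,14S)-13,14-epoxide of 21
Conditions: 1,2:4,5-di-O-isopropylidene-β-L-erythro-2,3-hexodiulo-2,6-pyranose (L-fructose-derived Shi ketone, 30 mol %), KHSO5 (as 2KHSO5·KHSO4·K2SO4), K2CO3, Bu4NHSO4, MeCN–CH2(OMe)2–aq. buffer (pH 10.5), 0 °C
Reagents that add atoms: potassium peroxymonosulfate, [K+].[O-]S(=O)(=O)OO
Why: In this Shi asymmetric epoxidation the dioxirane of the chiral ketone reacts only with the electron-rich trisubstituted 13(14)-alkene through a spiro transition state, and the L-fructose-derived catalyst is the enantiomer expected to give the (13S,14S)-epoxide from the E alkene by reagent control.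

Step 16
Reactants: 22 (13S,14S)-13,14-epoxide
Product: 23 (13R,14S)-13-hydroperoxy-14-hydroxy compound
Conditions: MoO2(acac)2 (10 mol %), anhydrous H2O2 in Et2O (excess), MgSO4, 0 °C to rt
Reagents that add atoms: hydrogen peroxide, OO
Why: In this molybdenum-catalysed perhydrolysis of a trisubstituted epoxide H2O2 attacks the more substituted C13 in a borderline SN2 manner with inversion, which converts the 13S epoxide carbon into the 13R tertiary hydroperoxide and leaves the old epoxide oxygen on C14.

Step 17
Reactants: 23 (13R,14S)-13-hydroperoxy-14-hydroxy compound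
Product: 24 (13R,14S)-14-hydroxy-13-(triethylsilylperoxy) compound
Conditions: Et3SiCl (1.1 equiv), imidazole, CH2Cl2, −20 °C
Reagents that add atoms: chlorotriethylsilane, CC[Si](Cl)(CC)CC
Why: The more acidic hydroperoxide, activated by the α-effect, is silylated much faster than the neopentyl-type secondary C14 alcohol, so the silyl peroxide should form selectively.

Step 18
Reactants: 24 (13R,14S)-14-hydroxy-13-(triethylsilylperoxy) compound
Product: 25 (13R,14E,16S)-13-(triethylsilylperoxy)-14-ene, still carrying the 6α- and 8α-triethylsilyl ethers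
Conditions: Ph2S[OC(CF3)2Ph]2, CH2Cl2, 0 °C to rt
Reagents that add atoms: none
Why: In this dialkoxysulfurane dehydration the C14 alkoxysulfonium ion undergoes anti-E2 elimination, which can only take a hydrogen from C15 because C13 is quaternary, and the less crowded antiperiplanar conformer gives the E 14(15)-alkene.

Step 19
Reactants: 25 (13R,14E,16S)-13-(triethylsilylperoxy)-14-ene
Product: 26 CNP0128148.1
Conditions: HF·pyridine, pyridine, THF, 0 °C to rt
Reagents that add atoms: none
Why: Fluoride-mediated cleavage of the two silyl ethers and the silyl peroxide under buffered, non-basic conditions should spare the hydroperoxide, the base-sensitive C16–H of the butenolide and the 6-hydroxy/18-ester pair.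

Compound list
1 | (+)-larixol, (13S)-labda-8(17),14-diene-6α,13-diol | CC1(C)CCC[C@@]2(C)[C@H]1[C@@H](O)CC(=C)[C@@H]2CC[C@](C)(O)C=C | starting material
2 | 6α-hydroxy-14,15-dinorlabd-8(17)-en-13-one | CC1(C)CCC[C@@]2(C)[C@H]1[C@@H](O)CC(=C)[C@@H]2CCC(C)=O | intermediate
3 | 8α,17-epoxy-6α-hydroxy-13,14,15,16-tetranorlabdan-12-yl acetate | CC1(C)CCC[C@@]2(C)[C@H]1[C@@H](O)C[C@@]3(OC3)[C@@H]2CCOC(C)=O | intermediate
4 | 6α,18:8α,17-diepoxy-13,14,15,16-tetranorlabdan-12-yl acetate | O1C[C@]2(C)CCC[C@@]3(C)[C@H]2[C@@H]1C[C@@]4(OC4)[C@@H]3CCOC(C)=O | intermediate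
5 | 6α,18-epoxy-13,14,15,16-tetranorlabdane-8α,12-diol | O1C[C@]2(C)CCC[C@@]3(C)[C@H]2[C@@H]1C[C@@](C)(O)[C@@H]3CCO | intermediate
6 | 6α,18-epoxy-8α-hydroxy-13,14,15,16-tetranorlabdan-12-yl acetate | O1C[C@]2(C)CCC[C@@]3(C)[C@H]2[C@@H]1C[C@@](C)(O)[C@@H]3CCOC(C)=O | intermediate
7 | 12-acetoxy-8α-hydroxy-13,14,15,16-tetranorlabdan-18,6α-olide | O=C1[C@]2(C)CCC[C@@]3(C)[C@H]2[C@@H](O1)C[C@@](C)(O)[C@@H]3CCOC(C)=O | intermediate
8 | potassium 6α,8α,12-trihydroxy-13,14,15,16-tetranorlabdan-18-oate | [K+].[O-]C(=O)[C@]1(C)CCC[C@@]2(C)[C@H]1[C@@H](O)C[C@@](C)(O)[C@@H]2CCO | intermediate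
9 | methyl 6α,8α,12-trihydroxy-13,14,15,16-tetranorlabdan-18-oate | COC(=O)[C@]1(C)CCC[C@@]2(C)[C@H]1[C@@H](O)C[C@@](C)(O)[C@@H]2CCO | intermediate
10 | methyl 6α,8α,12-tris(triethylsilyloxy)-13,14,15,16-tetranorlabdan-18-oate | COC(=O)[C@]1(C)CCC[C@@]2(C)[C@H]1[C@@H](O[Si](CC)(CC)CC)C[C@@](C)(O[Si](CC)(CC)CC)[C@@H]2CCO[Si](CC)(CC)CC | intermediate
11 | methyl 12-bromo-6α,8α-bis(triethylsilyloxy)-13,14,15,16-tetranorlabdan-18-oate | COC(=O)[C@]1(C)CCC[C@@]2(C)[C@H]1[C@@H](O[Si](CC)(CC)CC)C[C@@](C)(O[Si](CC)(CC)CC)[C@@H]2CCBr | intermediate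
12 | pent-3-yn-1-ol | CC#CCCO | starting material
13 | (E)-alkenylzirconocene chloride of 12 (Zr on C4, O-zirconated) | C/C(=C\CCO[Zr](Cl)(C1C=CC=C1)C1C=CC=C1)[Zr](Cl)(C1C=CC=C1)C1C=CC=C1 | intermediate
14 | (E)-4-bromopent-3-en-1-ol | C/C(Br)=C\CCO | intermediate
15 | (E)-4-bromopent-3-enal | C/C(Br)=C\CC=O | intermediate
16 | methyl propiolate | C#CC(=O)OC | starting material
17 | methyl 3-(methylzincio)propiolate | C[Zn]C#CC(=O)OC | intermediate
18 | methyl (4S,6E)-7-bromo-4-hydroxyoct-6-en-2-ynoate | C/C(Br)=C\C[C@H](O)C#CC(=O)OC | intermediate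
19 | methyl (2Z,4S,6E)-7-bromo-4-hydroxy-3-methylocta-2,6-dienoate | C/C(Br)=C\C[C@H](O)/C(C)=C\C(=O)OC | intermediate
20 | (5S)-5-[(2E)-3-bromobut-2-en-1-yl]-4-methylfuran-2(5H)-one | C/C(Br)=C\C[C@@H]1OC(=O)C=C1C | intermediate
21 | coupled (13E)-alkene, 6α,8α-bis(triethylsilyl) ether, (16S)-butenolide | COC(=O)[C@]1(C)CCC[C@@]2(C)[C@H]1[C@@H](O[Si](CC)(CC)CC)C[C@@](C)(O[Si](CC)(CC)CC)[C@@H]2CC/C(C)=C/C[C@@H]1OC(=O)C=C1C | intermediate
22 | (13S,14S)-13,14-epoxide of 21 | COC(=O)[C@]1(C)CCC[C@@]2(C)[C@H]1[C@@H](O[Si](CC)(CC)CC)C[C@@](C)(O[Si](CC)(CC)CC)[C@@H]2CC[C@]3(C)O[C@H]3C[C@@H]1OC(=O)C=C1C | intermediate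
23 | (13R,14S)-13-hydroperoxy-14-hydroxy compound | COC(=O)[C@]1(C)CCC[C@@]2(C)[C@H]1[C@@H](O[Si](CC)(CC)CC)C[C@@](C)(O[Si](CC)(CC)CC)[C@@H]2CC[C@](C)([C@@H](O)C[C@@H]1OC(=O)C=C1C)OO | intermediate
24 | (13R,14S)-14-hydroxy-13-(triethylsilylperoxy) compound | COC(=O)[C@]1(C)CCC[C@@]2(C)[C@H]1[C@@H](O[Si](CC)(CC)CC)C[C@@](C)(O[Si](CC)(CC)CC)[C@@H]2CC[C@](C)([C@@H](O)C[C@@H]1OC(=O)C=C1C)OO[Si](CC)(CC)CC | intermediate
25 | (13R,14E,16S)-13-(triethylsilylperoxy)-14-ene, 6α,8α-bis(triethylsilyl) ether | COC(=O)[C@]1(C)CCC[C@@]2(C)[C@H]1[C@@H](O[Si](CC)(CC)CC)C[C@@](C)(O[Si](CC)(CC)CC)[C@@H]2CC[C@](C)(/C=C/[C@@H]1OC(=O)C=C1C)OO[Si](CC)(CC)CC | intermediate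
26 | CNP0128148.1 | COC(=O)[C@]1(C)CCC[C@@]2(C)[C@H]1[C@@H](O)C[C@@](C)(O)[C@@H]2CC[C@](C)(/C=C/[C@@H]1OC(=O)C=C1C)OO | target

Total step count: 19. Longest linear sequence: 15 steps (steps 1–9 and 14–19 from larixol 1); the butenolide bromide 20 takes 4 steps (10–13).

Steps most likely to fail:

Step 14 (key coupling). Reductive homodimerisation or protodebromination of either bromide may outrun cross-coupling, oxidative addition to the hindered trisubstituted alkenyl bromide may be slow, and the alkene geometry may scramble at nickel. The fallback separates the two activation events. It sets out from 11: zinc insertion (Zn dust, cat. I2, DMA, 70 °C) gives the alkylzinc bromide F1, which is joined to 20 by a Negishi coupling under zerovalent palladium catalysis (Pd(OAc)2, 2-dicyclohexylphosphino-2',6'-dimethoxybiphenyl, THF–DMA, rt). It returns to the route at 21.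

Step 16 (perhydrolysis). The activated epoxide may ionise to an open tertiary cation, which erodes the configuration at C13, diverts attack to C14, or, after acid-promoted silyl loss, lets the 8-oxygen capture C13 as a tetrahydropyran; the β-hydroxy hydroperoxide may also cleave between C13 and C14. The fallback avoids the epoxide altogether and sets out from 21. A Schenck ene reaction with singlet oxygen (O2, tetraphenylporphyrin, visible light, CH2Cl2, −20 °C) abstracts a C15 hydrogen and delivers the bis(triethylsilyl) allylic hydroperoxide F2. Control at C13 is given up: the C13 epimer and the 14-hydroperoxy regioisomers are removed by HPLC, the epimers being diastereomers. HF·pyridine as in step 19 then returns the material to the route at 26.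

Step 18 (dehydration). Ionisation at C14 may lead to a 1,2-shift from the peroxide-bearing C13 or to O–O cleavage instead of anti-elimination toward C15, or the alkoxysulfurane may collapse to an ether. The fallback sets out from 24 and uses an intramolecular syn-elimination instead. The Burgess reagent (methyl N-(triethylammoniumsulfonyl)carbamate, benzene, rt) converts the C14 alcohol into the sulfamate salt F3, which on warming to 50 °C eliminates through a cyclic transition state toward C15. It returns to the route at 25.

Further compounds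
F1 | step 14 | alkylzinc bromide from 11 (C12–ZnBr) | COC(=O)[C@]1(C)CCC[C@@]2(C)[C@H]1[C@@H](O[Si](CC)(CC)CC)C[C@@](C)(O[Si](CC)(CC)CC)[C@@H]2CC[Zn]Br
F2 | step 16 | (13R,14E,16S)-13-hydroperoxide, 6α,8α-bis(triethylsilyl) ether | COC(=O)[C@]1(C)CCC[C@@]2(C)[C@H]1[C@@H](O[Si](CC)(CC)CC)C[C@@](C)(O[Si](CC)(CC)CC)[C@@H]2CC[C@](C)(/C=C/[C@@H]1OC(=O)C=C1C)OO
F3 | step 18 | triethylammonium C14 N-(methoxycarbonyl)sulfamate of 24 | COC(=O)[C@]1(C)CCC[C@@]2(C)[C@H]1[C@@H](O[Si](CC)(CC)CC)C[C@@](C)(O[Si](CC)(CC)CC)[C@@H]2CC[C@](C)([C@@H](OS(=O)(=O)[N-]C(=O)OC)C[C@@H]1OC(=O)C=C1C)OO[Si](CC)(CC)CC.CC[NH+](CC)CC
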